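No flask can spend more G than it was given, so the examination starts from that balance.

| setting | Monday's | Wednesday's | eta | beta |
|---|---|---|---|---|
| J | 31 mM | 31 mM | 31 mM | 31 mM |
| G | 1.4 equiv | 2.2 equiv | 1.00 equiv | 1.00 equiv |
| temperature | −45 °C | −20 °C | −40 °C | 0 °C |
| remark | run made earlier | run made earlier |  |  |
| time |  |  | 3.0 min | 3.0 min |

- Monday's (time / min: L / %, D / %): 2.00: 6, 0; 3.00: 4, 0; 4.00: 9, 0; 6.00: 11, 0; 10.0: 19, 3; 15.0: 21, 7; 25.0: 30, 9
- Wednesday's (time / min: L / %, D / %): 0.833: 29, 6; 2.00: 45, 17; 2.50: 43, 17; 4.00: 43, 31; 5.00: 38, 39; 6.00: 36, 44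

(each reading ± 1.5 percentage points)

- which one finishes higher in share of L in all that became L or D ("neither" within 2 percentage points) (eta / beta / neither)
- share of L in all that became L or D, eta
- share of L in all that became L or D, beta



*What does G pay for?* I read D as lagging L, so I take one G for each L and a second for each D. With J and G charged equally in eta and beta, that reading makes G the limiting reagent.

*What do you carry?* I carry the G bill, the G that L and D cost per unit of L and D together, which is (L + 2D)/(L + D). The share of L is then 2 minus the bill.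

*Where do you read it?* I read it at Wednesday's highest L reading, 2.00 min: L 45% and D 17% cost 79.0% of the J charged, so the bill is 1.27.

*But Wednesday's had 2.2 equiv of G, and beta has 1.00 equiv.* In my reading both steps use G, so the ratio of their speeds contains no G, and the bill at equal progress should not follow the charge.

*Does beta get that far?* Per equivalent of G, the early L readings rise by a factor of 9.85 from Monday's to Wednesday's. That factor exceeds the 2.20 by which beta's G charge is smaller than Wednesday's, and beta, at 0 °C, is warmer than Wednesday's, so I expect beta to reach that progress within 3.0 min, though this is an expectation from a colder pair of runs.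

*And the temperature?* That is the weak spot, since I cannot remove it. The bill is a reading with its scatter, carried unadjusted from −20 °C, and it gives beta 72.6%.

*Eta?* Eta at −40 °C stands near Monday's −45 °C, and Monday's D still reads 0% at 6.00 min with L at 11%. So I put eta's bill close to 1 and eta above beta.

The forecast names eta, with 97% for eta and 76% for beta, and says of beta that “G depletes, so conversion is about 50–60%”; my beta lies below it.

The flask gives eta as the higher, eta at 96.2% and beta at 65.7%, so beta's bill, counted on L and D as before, is 1.34 against the 1.27 I carried.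

    L ⇌ E (K = 0.460, k = 0.00390 s⁻¹, Ea = 75.0 kJ mol⁻¹, ΔH = −55.0 kJ mol⁻¹)
    J + G → E (k = 0.0160 L mol⁻¹ s⁻¹, Ea = 40.0 kJ mol⁻¹)
    2 J → Q (k = 0.0700 L mol⁻¹ s⁻¹, Ea = 50.0 kJ mol⁻¹)
    J ⇌ Z (K = 0.600, k = 0.00280 s⁻¹, Ea = 71.0 kJ mol⁻¹, ΔH = −10.0 kJ mol⁻¹)
    G + L → D (k = 0.340 L mol⁻¹ s⁻¹, Ea = 42.0 kJ mol⁻¹)
    J + G → L (k = 0.960 L mol⁻¹ s⁻¹, Ea = 53.0 kJ mol⁻¹)
    (constants at 0 °C)

Take eta with one change, G raised to 2.50 equiv, and reckon the bill the same way. At 3.00 min this neighbour holds L 18.6% and D 1.89%, against L 8.44% and D 0.330% in eta. Its bill is 1.09, where eta's was 1.04, and its share of L is 90.7%. J stands at 77% of its charge, and G stands at 91% of its own charge.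

The earlier runs and the new flask are simulated with made-up constants; the scatter is artificial.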